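Ring B (C5–C10, labdane numbering) carries the ether oxygen at C8 next to the quaternary C10, the retron of a 2-oxygenated-diene Diels–Alder reaction. Everything rests on an intramolecular [4+2] cycloaddition of an acyclic triene in which a 2-methoxydiene (C7=C8(OMe)–C9=C10) and an (E)-vinyl sulfone (C5=C6) are joined by the C1–C4 chain that already holds the (3S)-bromide and the C4 gem-dimethyl group. One operation forms C5–C10 and C6–C7, closes rings A and B as a trans-decalin and sets C5 and C10 under control of C3. The C8 ketone so revealed is turned into the axial-methyl tertiary ether; ring-closing metathesis builds the oxocane and epoxidation ends the route.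

Key step: step 11

Remark on notation: atoms carry labdane numbers (ring A = C1–C5 and C10; ring B = C5–C10; chain C11–C16 on C9; C17 on C8; C20 on C10), and β is the face of C20.
Remark on intermediates: alkali-metal enolates and alkoxides formed by simple deprotonation are treated as salt forms of the numbered compounds and are not numbered separately.

Step 1
Reactants: 1 3,3-dimethylpent-4-enoic acid; 2 (R)-4-benzyloxazolidin-2-one
Product: 4 (R)-4-benzyl-3-(3,3-dimethylpent-4-enoyl)oxazolidin-2-one, via mixed pivalic anhydride 3 (not isolated)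
Conditions: PivCl, Et3N, THF, −20 °C; then 2, LiCl, rt
Reagents that add atoms: none
Why: N-acylation of the oxazolidinone through a mixed anhydride is a standard auxiliary attachment, the hindered pivaloyl carbonyl steering attack to the substrate carbonyl; no stereocenter is formed.

Step 2
Reactants: 4 (R)-4-benzyl-3-(3,3-dimethylpent-4-enoyl)oxazolidin-2-one
Product: 6 (R)-4-benzyl-3-[(2R)-2-bromo-3,3-dimethylpent-4-enoyl]oxazolidin-2-one, via dibutylboron Z-enolate 5 (not isolated)
Conditions: Bu2BOTf, iPr2NEt, CH2Cl2, −78 → 0 °C; then NBS, −78 °C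
Reagents that add atoms: N-bromosuccinimide, O=C1CCC(=O)N1Br
Why: auxiliary-controlled electrophilic α-bromination of the Z-boron enolate, a reaction type established for β-quaternary acyl imides, in which NBS attacks the enolate face opposite the benzyl group and so sets the (2R) C–Br centre that becomes C3.

Step 3
Reactants: 6 (R)-4-benzyl-3-[(2R)-2-bromo-3,3-dimethylpent-4-enoyl]oxazolidin-2-one
Product: 7 (2R)-2-bromo-3,3-dimethylpent-4-en-1-ol
Conditions: LiBH4, Et2O, H2O (1 equiv), 0 °C
Reagents that add atoms: none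
Why: reductive cleavage of the imide by hydride attack on the exocyclic carbonyl should release the primary alcohol and the recoverable auxiliary at 0 °C, while the neopentylic C–Br centre is too hindered for displacement and keeps its configuration.

Step 4
Reactants: 7 (2R)-2-bromo-3,3-dimethylpent-4-en-1-ol
Product: 8 (2R)-2-bromo-3,3-dimethylpent-4-en-1-yl trifluoromethanesulfonate
Conditions: Tf2O, 2,6-lutidine, CH2Cl2, −78 °C (used at once)
Reagents that add atoms: trifluoromethanesulfonic anhydride, O=S(=O)(OS(=O)(=O)C(F)(F)F)C(F)(F)F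
Why: O-sulfonylation of the primary alcohol gives an alkyl triflate that is a far better SN2 electrophile than the hindered secondary bromide, and C3 is not touched.

Step 5
Reactants: 9 methyl acetoacetate; 10 2-(2-bromoethyl)-2-methyl-1,3-dioxolane
Product: 11 methyl 2-acetyl-4-(2-methyl-1,3-dioxolan-2-yl)butanoate (racemic)
Conditions: NaH, NaI (cat.), THF/DMF, 0 → 60 °C
Reagents that add atoms: none
Why: acetoacetic ester alkylation, the C-alkylation of a stabilised sodium enolate with a primary bromide under iodide catalysis; the new stereocenter is of no consequence because it becomes sp2 in step 7.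

Step 6
Reactants: 11 methyl 2-acetyl-4-(2-methyl-1,3-dioxolan-2-yl)butanoate; 8 (2R)-2-bromo-3,3-dimethylpent-4-en-1-yl trifluoromethanesulfonate
Product: 12 methyl (6S)-6-bromo-7,7-dimethyl-2-[2-(2-methyl-1,3-dioxolan-2-yl)ethyl]-3-oxonon-8-enoate
Conditions: 11, NaH, THF, 0 °C; n-BuLi, 0 °C; then 8, −78 → −20 °C
Reagents that add atoms: none
Why: γ-alkylation of a β-keto ester dianion, which reacts at its more basic terminal carbon (C1) and should displace the primary triflate by SN2 at low temperature much faster than the hindered secondary bromide can react, joining the two fragments at C1–C2 with C3 unchanged.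

Step 7
Reactants: 12 methyl (6S)-6-bromo-7,7-dimethyl-2-[2-(2-methyl-1,3-dioxolan-2-yl)ethyl]-3-oxonon-8-enoate
Product: 13 methyl (2Z,6S)-6-bromo-7,7-dimethyl-2-[2-(2-methyl-1,3-dioxolan-2-yl)ethyl]-3-(trifluoromethylsulfonyloxy)nona-2,8-dienoate
Conditions: Tf2O, saturated aqueous LiOH, PhMe, 5 °C
Reagents that add atoms: trifluoromethanesulfonic anhydride, O=S(=O)(OS(=O)(=O)C(F)(F)F)C(F)(F)F
Why: O-triflation of the lithium-chelated β-keto ester enolate, in which chelation between the enolate oxygen and the ester carbonyl should hold the triflate cis to the ester and give the Z enol triflate.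

Step 8
Reactants: 13 methyl (2Z,6S)-6-bromo-7,7-dimethyl-2-[2-(2-methyl-1,3-dioxolan-2-yl)ethyl]-3-(trifluoromethylsulfonyloxy)nona-2,8-dienoate
Product: 14 methyl (2E,6S)-6-bromo-3,7,7-trimethyl-2-[2-(2-methyl-1,3-dioxolan-2-yl)ethyl]nona-2,8-dienoate
Conditions: MeMgBr, Fe(acac)3 (5 mol %), THF/NMP, −30 °C
Reagents that add atoms: methylmagnesium bromide, C[Mg]Br
Why: iron-catalysed cross-coupling of an activated enol triflate with a Grignard reagent proceeds with retention of alkene geometry and faster than any reaction of the ester, ketal or hindered bromide, placing the C10 methyl cis and the tether trans to the ester carbon.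

Step 9
Reactants: 14 methyl (2E,6S)-6-bromo-3,7,7-trimethyl-2-[2-(2-methyl-1,3-dioxolan-2-yl)ethyl]nona-2,8-dienoate
Product: 16 methyl (2E,6S,8E)-6-bromo-3,7,7-trimethyl-2-[2-(2-methyl-1,3-dioxolan-2-yl)ethyl]-9-(phenylsulfonyl)nona-2,8-dienoate, via β-iodo sulfone 15 (not isolated)
Conditions: PhSO2Na, I2, EtOAc/H2O, rt, visible light; then Et3N, MeCN, 0 °C
Reagents that add atoms: sodium benzenesulfinate, [Na+].[O-]S(=O)c1ccccc1
Why: radical iodosulfonylation followed by dehydroiodination, in which the sulfonyl radical adds to the terminal carbon of the only unhindered electron-rich alkene (the tetrasubstituted enoate is inert) and base-induced loss of HI gives the conjugated E vinyl sulfone.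

Step 10
Reactants: 16 methyl (2E,6S,8E)-6-bromo-3,7,7-trimethyl-2-[2-(2-methyl-1,3-dioxolan-2-yl)ethyl]-9-(phenylsulfonyl)nona-2,8-dienoate
Product: 17 2-[(3E,7S,9E)-7-bromo-3-(1-methoxyethenyl)-4,8,8-trimethyl-10-(phenylsulfonyl)deca-3,9-dien-1-yl]-2-methyl-1,3-dioxolane
Conditions: Cp2TiMe2, PhMe/THF, 65 °C, dark
Reagents that add atoms: dimethyltitanocene, C[Ti](C)(C1C=CC=C1)C1C=CC=C1
Why: Petasis methylenation converts the ester carbonyl into a 1-methoxyvinyl group without enolisation and tolerates sulfone, ketal and bromide, giving the acid-sensitive 2-methoxy-1,3-diene below the temperature of cycloaddition.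

Step 11
Reactants: 17 2-[(3E,7S,9E)-7-bromo-3-(1-methoxyethenyl)-4,8,8-trimethyl-10-(phenylsulfonyl)deca-3,9-dien-1-yl]-2-methyl-1,3-dioxolane
Product: 18 trans-fused bicyclic enol ether (3β-Br, 5α-H, 6α-SO2Ph, 10β-Me; C8(OMe)=C9; ketal chain on C9)
Conditions: PhMe (0.01 M), BHT, K2CO3, 130 °C, sealed tube
Reagents that add atoms: none
Why: Concerted but asynchronous thermal intramolecular Diels–Alder reaction: the 2-methoxydiene C7=C8–C9=C10 adds suprafacially to the E vinyl sulfone C5=C6, whose sulfonyl group should lower the barrier enough for cyclisation near 130 °C, where the [1,5]-hydrogen shift open to the Z-methyl diene is slow and reversible. The closest known reaction type is the cycloaddition of terminally activated 1,7,9-decatrienes that gives angularly methylated trans-decalins. Ring A closes by C5–C10 bond formation across the four-carbon tether C1–C4 (fused mode, new six-membered ring), and ring B is the cyclohexene made by the [4+2] event itself (C5–C10 and C6–C7 formed, C8=C9 left as the enol ether). C10 and C5 are set relative to each other by the geometry of the C9=C10 alkene (tether outside, methyl inside) together with the endo placement of the sulfone, which leads to the trans ring fusion; C6 follows from suprafacial addition to the E dienophile and is erased in step 12. The absolute sense at C5 and C10 is relayed from the (3S)-bromide, which should prefer the equatorial position of the chair-like tether. The step needs fused over bridged regiochemistry (secured by the short tether), trans over cis fusion (endo sulfone) and facial selectivity with respect to C3 (equatorial bromide); the last is the weakest control element, so a minor diastereomer may have to be removed by chromatography.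

Step 12
Reactants: 18 trans-fused bicyclic enol ether
Product: 20 3β-bromo Δ6-decalin-8-one (enone; 5α-H, 9β chain, 10β-Me), via β-sulfonyl ketone 19 (not isolated)
Conditions: oxalic acid (cat.), THF/H2O, 0 °C → rt; then DBU, CH2Cl2, 0 °C
Reagents that add atoms: water, O
Why: mild acid hydrolysis of the methyl enol ether, much faster than ketal cleavage, protonates C9 from the less hindered α face to give the equatorial 9β chain and the C8 ketone, and the β-sulfonyl ketone then loses benzenesulfinate by E1cB elimination to give the conjugated enone.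

Step 13
Reactants: 20 3β-bromo Δ6-decalin-8-one
Product: 21 3β-bromo trans-decalin-8-one (5α-H, 9β chain, 10β-Me)
Conditions: H2 (1 atm), Pd/C, EtOAc, rt
Reagents that add atoms: none
Why: catalytic hydrogenation of the unhindered disubstituted enone alkene is fast in neutral solvent, no other alkene is present, and hydrogenolysis of the hindered equatorial secondary bromide should be slow without base.

Step 14
Reactants: 21 3β-bromo trans-decalin-8-one
Product: 22 3β-bromo 8(17)-methylene trans-decalin (9β ketal chain)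
Conditions: Ph3PCH3Br, KOtBu, PhMe, 90 °C
Reagents that add atoms: methyltriphenylphosphonium bromide, C[P+](c1ccccc1)(c1ccccc1)c1ccccc1.[Br-]
Why: Wittig methylenation at elevated temperature is the established way to convert hindered α-branched cyclohexanones into exocyclic alkenes; C9 already has its thermodynamically preferred equatorial configuration and the equatorial bromide has no antiperiplanar hydrogen for E2.

Step 15
Reactants: 22 3β-bromo 8(17)-methylene trans-decalin
Product: 24 3β-bromo-8α-hydroxy-8β-methyl trans-decalin (9β ketal chain), via organomercurial 23 (not isolated)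
Conditions: Hg(OAc)2, THF/H2O, rt; then NaOH, NaBH4, 0 °C
Reagents that add atoms: water, O
Why: Markovnikov oxymercuration–demercuration, in which water opens the mercurinium ion at tertiary C8 from the α face because the axial β trajectory is blocked by the syn-axial C20 methyl, giving the equatorial 8α-hydroxyl and, after reduction of the C–Hg bond, the axial 8β-methyl.

Step 16
Reactants: 24 3β-bromo-8α-hydroxy-8β-methyl trans-decalin; 25 allyl bromide
Product: 26 8α-allyl ether (3β-Br, 9β ketal chain)
Conditions: KH, THF, 0 °C; then 25, Bu4NI (cat.), 0 → 50 °C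
Reagents that add atoms: none
Why: Williamson etherification of the tertiary potassium alkoxide with a reactive allylic halide is feasible for hindered alcohols, and the rigid equatorial C3 bromide is inert to SN2 and E2 under these conditions.

Step 17
Reactants: 26 8α-allyl ether
Product: 27 8α-allyloxy methyl ketone (C13 ketone; 3β-Br)
Conditions: PPTS, acetone/H2O, 55 °C
Reagents that add atoms: water, O
Why: acid-catalysed ketal hydrolysis with a weak pyridinium acid unmasks the methyl ketone while the tertiary allyl ether and the alkyl bromide remain intact.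

Step 18
Reactants: 27 8α-allyloxy methyl ketone
Product: 28 8α-allyloxy-9β-(3-methylbut-3-enyl) diene (3β-Br)
Conditions: Ph3PCH3Br, KOtBu, THF, 0 °C → rt
Reagents that add atoms: methyltriphenylphosphonium bromide, C[P+](c1ccccc1)(c1ccccc1)c1ccccc1.[Br-]
Why: Wittig methylenation of the unhindered methyl ketone gives the 1,1-disubstituted alkene needed as the second metathesis partner.

Step 19
Reactants: 28 8α-allyloxy-9β-(3-methylbut-3-enyl) diene
Product: 29 tricyclic (13Z)-oxocene (3β-bromo-8α,15-epoxylabd-13-ene)
Conditions: (H2IMes)(PCy3)Cl2Ru=CHPh (second-generation Grubbs catalyst, 5 mol %), PhMe (2 mM), 80 °C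
Reagents that add atoms: none
Why: ring-closing metathesis of the monosubstituted allyl ether with the 1,1-disubstituted alkene at high dilution should close the eight-membered ring, the trans-diequatorial chains on ring B preorganising the closure and the ring size enforcing the Z trisubstituted C13=C14 alkene.

Step 20
Reactants: 29 tricyclic (13Z)-oxocene
Product: 30 CNP0311742.2, (3S,5R,8R,9R,10S,13R,14S)-3-bromo-8,15:13,14-diepoxylabdane
Conditions: mCPBA, NaHCO3, CH2Cl2, 0 °C
Reagents that add atoms: meta-chloroperoxybenzoic acid, O=C(OO)c1cccc(Cl)c1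
Why: Prilezhaev epoxidation of the only alkene by peripheral attack, the oxocene being expected to fold its C13=C14 unit towards the α face, away from the axial 8β-methyl, so that the exposed face leads to the (13R,14S)-epoxide, with syn addition keeping C12 and C15 cis.

Compound list
1 | 3,3-dimethylpent-4-enoic acid | OC(=O)CC(C)(C)C=C | starting material
2 | (R)-4-benzyloxazolidin-2-one | O=C1N[C@H](Cc2ccccc2)CO1 | starting material
3 | 3,3-dimethylpent-4-enoic pivalic anhydride | CC(C)(C)C(=O)OC(=O)CC(C)(C)C=C | intermediate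
4 | (R)-4-benzyl-3-(3,3-dimethylpent-4-enoyl)oxazolidin-2-one | O=C(CC(C)(C)C=C)N1[C@H](Cc2ccccc2)COC1=O | intermediate
5 | dibutylboron Z-enolate of 4 | CCCCB(CCCC)O/C(=C\C(C)(C)C=C)N1[C@H](Cc2ccccc2)COC1=O | intermediate
6 | (R)-4-benzyl-3-[(2R)-2-bromo-3,3-dimethylpent-4-enoyl]oxazolidin-2-one | O=C([C@H](Br)C(C)(C)C=C)N1[C@H](Cc2ccccc2)COC1=O | intermediate
7 | (2R)-2-bromo-3,3-dimethylpent-4-en-1-ol | OC[C@H](Br)C(C)(C)C=C | intermediate
8 | (2R)-2-bromo-3,3-dimethylpent-4-en-1-yl trifluoromethanesulfonate | FC(F)(F)S(=O)(=O)OC[C@H](Br)C(C)(C)C=C | intermediate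
9 | methyl acetoacetate | COC(=O)CC(C)=O | starting material
10 | 2-(2-bromoethyl)-2-methyl-1,3-dioxolane | CC1(CCBr)OCCO1 | starting material
11 | methyl 2-acetyl-4-(2-methyl-1,3-dioxolan-2-yl)butanoate | COC(=O)C(CCC1(C)OCCO1)C(C)=O | intermediate
12 | methyl (6S)-6-bromo-7,7-dimethyl-2-[2-(2-methyl-1,3-dioxolan-2-yl)ethyl]-3-oxonon-8-enoate | COC(=O)C(CCC1(C)OCCO1)C(=O)CC[C@H](Br)C(C)(C)C=C | intermediate
13 | methyl (2Z,6S)-6-bromo-7,7-dimethyl-2-[2-(2-methyl-1,3-dioxolan-2-yl)ethyl]-3-(trifluoromethylsulfonyloxy)nona-2,8-dienoate | COC(=O)/C(CCC1(C)OCCO1)=C(\OS(=O)(=O)C(F)(F)F)CC[C@H](Br)C(C)(C)C=C | intermediate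
14 | methyl (2E,6S)-6-bromo-3,7,7-trimethyl-2-[2-(2-methyl-1,3-dioxolan-2-yl)ethyl]nona-2,8-dienoate | COC(=O)/C(CCC1(C)OCCO1)=C(\C)CC[C@H](Br)C(C)(C)C=C | intermediate
15 | methyl (2E,6S)-6-bromo-8-iodo-3,7,7-trimethyl-2-[2-(2-methyl-1,3-dioxolan-2-yl)ethyl]-9-(phenylsulfonyl)non-2-enoate (C8 epimers) | COC(=O)/C(CCC1(C)OCCO1)=C(\C)CC[C@H](Br)C(C)(C)C(I)CS(=O)(=O)c1ccccc1 | intermediate
16 | methyl (2E,6S,8E)-6-bromo-3,7,7-trimethyl-2-[2-(2-methyl-1,3-dioxolan-2-yl)ethyl]-9-(phenylsulfonyl)nona-2,8-dienoate | COC(=O)/C(CCC1(C)OCCO1)=C(\C)CC[C@H](Br)C(C)(C)/C=C/S(=O)(=O)c1ccccc1 | intermediate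
17 | 2-[(3E,7S,9E)-7-bromo-3-(1-methoxyethenyl)-4,8,8-trimethyl-10-(phenylsulfonyl)deca-3,9-dien-1-yl]-2-methyl-1,3-dioxolane | C=C(OC)/C(CCC1(C)OCCO1)=C(\C)CC[C@H](Br)C(C)(C)/C=C/S(=O)(=O)c1ccccc1 | intermediate
18 | trans-fused bicyclic enol ether (3β-Br, 5α-H, 6α-SO2Ph, 10β-Me; C8(OMe)=C9; 9-[2-(2-methyl-1,3-dioxolan-2-yl)ethyl]) | CC1(C)[C@@H](Br)CC[C@]2(C)C(CCC3(C)OCCO3)=C(OC)C[C@H](S(=O)(=O)c3ccccc3)[C@@H]12 | intermediate
19 | 3β-bromo-6α-(phenylsulfonyl) trans-decalin-8-one (9β ketal chain) | CC1(C)[C@@H](Br)CC[C@]2(C)[C@@H](CCC3(C)OCCO3)C(=O)C[C@H](S(=O)(=O)c3ccccc3)[C@@H]12 | intermediate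
20 | 3β-bromo Δ6-decalin-8-one (5α-H, 9β ketal chain, 10β-Me) | CC1(C)[C@@H](Br)CC[C@]2(C)[C@@H](CCC3(C)OCCO3)C(=O)C=C[C@@H]12 | intermediate
21 | 3β-bromo trans-decalin-8-one (9β ketal chain) | CC1(C)[C@@H](Br)CC[C@]2(C)[C@@H](CCC3(C)OCCO3)C(=O)CC[C@@H]12 | intermediate
22 | 3β-bromo 8(17)-methylene trans-decalin (9β ketal chain) | CC1(C)[C@@H](Br)CC[C@]2(C)[C@@H](CCC3(C)OCCO3)C(=C)CC[C@@H]12 | intermediate
23 | 17-(acetoxymercurio)-3β-bromo-8α-hydroxy trans-decalin (9β ketal chain) | CC1(C)[C@@H](Br)CC[C@]2(C)[C@@H](CCC3(C)OCCO3)[C@](C[Hg]OC(C)=O)(O)CC[C@@H]12 | intermediate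
24 | 3β-bromo-8α-hydroxy-8β-methyl trans-decalin (9β ketal chain) | CC1(C)[C@@H](Br)CC[C@]2(C)[C@@H](CCC3(C)OCCO3)[C@](C)(O)CC[C@@H]12 | intermediate
25 | allyl bromide | C=CCBr | starting material
26 | 8α-allyl ether of 24 | CC1(C)[C@@H](Br)CC[C@]2(C)[C@@H](CCC3(C)OCCO3)[C@](C)(OCC=C)CC[C@@H]12 | intermediate
27 | 8α-allyloxy-3β-bromo decalin with 9β-(3-oxobutyl) chain | CC1(C)[C@@H](Br)CC[C@]2(C)[C@@H](CCC(C)=O)[C@](C)(OCC=C)CC[C@@H]12 | intermediate
28 | 8α-allyloxy-3β-bromo decalin with 9β-(3-methylbut-3-enyl) chain | CC1(C)[C@@H](Br)CC[C@]2(C)[C@@H](CCC(C)=C)[C@](C)(OCC=C)CC[C@@H]12 | intermediate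
29 | (13Z)-3β-bromo-8α,15-epoxylabd-13-ene (tricyclic oxocene) | CC1(C)[C@@H](Br)CC[C@]2(C)[C@H]3CC/C(C)=C\CO[C@]3(C)CC[C@@H]12 | intermediate
30 | CNP0311742.2, (3S,5R,8R,9R,10S,13R,14S)-3-bromo-8,15:13,14-diepoxylabdane | CC1(C)[C@@H](Br)CC[C@]2(C)[C@H]3CC[C@@]4(C)O[C@H]4CO[C@]3(C)CC[C@@H]12 | target

Total step count: 20. Longest linear sequence: 19 steps (steps 1–4, then 6–20; step 5 makes the second fragment).

Steps most likely to fail

Step 11 (key cycloaddition). The hindered tetrasubstituted diene may cyclise so slowly that the [1,5]-hydrogen shift or hydrolysis of the methoxydiene competes, and the remote equatorial bromide may discriminate poorly between the two diene faces. The fallback sets out from 14 and comes back at 20. Aminolysis of 14 (MeNHOMe·HCl, iPrMgCl) would give the Weinreb amide F1, and MeMgBr the methyl enone F2. Radical nitration of the terminal alkene (tBuONO, TEMPO) would give the (E)-nitroalkene F3, and TBSOTf/Et3N the 2-silyloxydiene F4. Because a nitroalkene is a much stronger dienophile, F4 should cyclise at 25–60 °C to the nitro cycloadduct F5; the lower temperature suppresses the sigmatropic shift and sharpens the conformational preference. Bu4NF would then cleave the silyl enol ether and expel nitrite to give enone 20.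

Step 6 (fragment union). The strongly basic dianion may cause elimination of triflic acid from the β-bromo triflate, or attack at bromine, instead of substitution at C2. The fallback sets out from 8 and comes back at 12. The soft nucleophile NaCH(CO2Me)2 would displace the triflate to give the malonate F6. Saponification (KOH) would give the diacid F7, and thermal decarboxylation the acid F8; the neopentylic bromide should resist lactonisation. (COCl)2 would give the acid chloride F9. Crossed Claisen C-acylation of the lithium enolate (LiN(iPr)2, 2 equiv, −78 °C) of the ester F10 with F9 would give 12; F10 is made from commercial methyl 5-oxohexanoate with ethylene glycol and TsOH.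

Step 20 (epoxidation). The peracid may attack the undesired face of the oxocene if the ring populates the other fold, giving the 13,14-diepimeric epoxide. The fallback sets out from 29 and comes back at 30. NBS in wet DME would add Br+ to the same exposed face and water anti at tertiary C13, giving the bromohydrin F11. K2CO3 in MeOH would then close the epoxide with inversion at C14, so that the oxygen ends on the face opposite to that reached by direct epoxidation.

Further compounds
F1 | step 11 | (2E,6S)-6-bromo-N-methoxy-N,3,7,7-tetramethyl-2-[2-(2-methyl-1,3-dioxolan-2-yl)ethyl]nona-2,8-dienamide | CON(C)C(=O)/C(CCC1(C)OCCO1)=C(\C)CC[C@H](Br)C(C)(C)C=C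
F2 | step 11 | (3E,7S)-7-bromo-4,8,8-trimethyl-3-[2-(2-methyl-1,3-dioxolan-2-yl)ethyl]deca-3,9-dien-2-one | CC(=O)/C(CCC1(C)OCCO1)=C(\C)CC[C@H](Br)C(C)(C)C=C
F3 | step 11 | (3E,7S,9E)-7-bromo-4,8,8-trimethyl-3-[2-(2-methyl-1,3-dioxolan-2-yl)ethyl]-10-nitrodeca-3,9-dien-2-one | CC(=O)/C(CCC1(C)OCCO1)=C(\C)CC[C@H](Br)C(C)(C)/C=C/[N+](=O)[O-]
F4 | step 11 | tert-butyldimethylsilyl dienol ether of F3 (2-silyloxy-1,3-diene) | C=C(O[Si](C)(C)C(C)(C)C)/C(CCC1(C)OCCO1)=C(\C)CC[C@H](Br)C(C)(C)/C=C/[N+](=O)[O-]
F5 | step 11 | trans-fused nitro cycloadduct (3β-Br, 5α-H, 6α-NO2, 10β-Me; C8(OTBS)=C9) | CC1(C)[C@@H](Br)CC[C@]2(C)C(CCC3(C)OCCO3)=C(O[Si](C)(C)C(C)(C)C)C[C@H]([N+](=O)[O-])[C@@H]12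
F6 | step 6 | dimethyl 2-[(2S)-2-bromo-3,3-dimethylpent-4-en-1-yl]propanedioate | COC(=O)C(C[C@H](Br)C(C)(C)C=C)C(=O)OC
F7 | step 6 | 2-[(2S)-2-bromo-3,3-dimethylpent-4-en-1-yl]propanedioic acid | OC(=O)C(C[C@H](Br)C(C)(C)C=C)C(=O)O
F8 | step 6 | (4S)-4-bromo-5,5-dimethylhept-6-enoic acid | OC(=O)CC[C@H](Br)C(C)(C)C=C
F9 | step 6 | (4S)-4-bromo-5,5-dimethylhept-6-enoyl chloride | ClC(=O)CC[C@H](Br)C(C)(C)C=C
F10 | step 6 | methyl 4-(2-methyl-1,3-dioxolan-2-yl)butanoate | COC(=O)CCCC1(C)OCCO1
F11 | step 20 | 3β,14-dibromo-8α,15-epoxylabdan-13-ol (bromohydrin; 13-OH on the face of the future epoxide, 14-Br opposite) | CC1(C)[C@@H](Br)CC[C@]2(C)[C@H]3CC[C@@](C)(O)[C@H](Br)CO[C@]3(C)CC[C@@H]12
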